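**Retrosynthetic overview**
- The target is unmasked in one BCl3 operation from a (2R,3R)-6-O-benzyl-5-O-methyl-3-methoxyflavanone (benzyl ether plus the carbonyl-chelated 5-OMe).
- Ring C is the only ring formed, and it is formed last: a chalcone-isomerase-like 6-endo oxa-Michael closure of a 2'-hydroxy-α-methoxychalcone. The 3-OMe is already in the chalcone, so one catalytic step sets C2 (catalyst control) and C3 (thermodynamic trans protonation).
- The α-methoxychalcone comes from a Claisen–Schmidt union of a ring A ω-methoxyacetophenone with 3-hydroxy-4,5-dimethoxybenzaldehyde (ring B).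
- The ring A ketone comes from acylation of 2,6-dimethoxyhydroquinone with methoxyacetic acid, then selective benzylation. Rings A and B are bought as arenes.

Assumption: the three starting materials are catalogue compounds, and whichever of the pseudoenantiomeric quinine- and quinidine-derived thioureas gives the (2R) sense in an analytical run is used.

**Route**

Step 1
Reactants: 1 2,6-dimethoxybenzene-1,4-diol; 2 methoxyacetic acid
Product: 3 1-(3,6-dihydroxy-2,4-dimethoxyphenyl)-2-methoxyethan-1-one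
Conditions: BF3·OEt2 (as solvent), N2, 85 °C, 3 h; then H2O
Reagents that add atoms: none
Why: Friedel–Crafts acylation at a phloroglucinol-like position (ortho to OH, ortho and para to OMe); the two open ring positions are equivalent, the ketone product is deactivated against a second acylation, and no stereocenter is formed.

Step 2
Reactants: 3 1-(3,6-dihydroxy-2,4-dimethoxyphenyl)-2-methoxyethan-1-one
Product: 4 1-[3-(benzyloxy)-6-hydroxy-2,4-dimethoxyphenyl]-2-methoxyethan-1-one
Conditions: BnBr (1.05 equiv), K2CO3 (1.1 equiv), acetone, reflux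
Reagents that add atoms: benzyl bromide, BrCc1ccccc1
Why: Williamson ether synthesis in which the 6-OH is held in a hydrogen bond to the ketone and is far less nucleophilic, so one equivalent of BnBr alkylates only the 3-OH; this blocks the oxidation-prone hydroquinone and no stereocenter is formed.

Step 3
Reactants: 4 1-[3-(benzyloxy)-6-hydroxy-2,4-dimethoxyphenyl]-2-methoxyethan-1-one; 5 3-hydroxy-4,5-dimethoxybenzaldehyde
Product: 7 (Z)-1-[3-(benzyloxy)-6-hydroxy-2,4-dimethoxyphenyl]-3-(3-hydroxy-4,5-dimethoxyphenyl)-2-methoxyprop-2-en-1-one, via aldol adduct 6 (not isolated)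
Conditions: KOH (50 % aq, 10 equiv), EtOH, N2, rt, 48 h; then 1 M HCl, 0 °C
Reagents that add atoms: none
Why: Claisen–Schmidt (aldol) condensation in which the α-methoxy ketone enolate adds to the non-enolisable aldehyde (its meta-phenoxide is not conjugated to the formyl group) and adduct 6 loses hydroxide by E1cB to give the more stable Z enol ether with the aryl group trans to the carbonyl; strong base keeps the product as the open chalcone phenoxide until the cold acid quench.

Step 4
Reactants: 7 (Z)-1-[3-(benzyloxy)-6-hydroxy-2,4-dimethoxyphenyl]-3-(3-hydroxy-4,5-dimethoxyphenyl)-2-methoxyprop-2-en-1-one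
Product: 9 (2R,3R)-6-(benzyloxy)-2-(3-hydroxy-4,5-dimethoxyphenyl)-3,5,7-trimethoxy-2,3-dihydro-4H-chromen-4-one, via C3-enol 8 (not isolated)
Conditions: 1-[3,5-bis(trifluoromethyl)phenyl]-3-(6'-methoxycinchonan-9-yl)thiourea (10 mol %, 9-epi-quinine or 9-epi-quinidine series, the pseudoenantiomer that gives 2R), toluene–CH2Cl2 4:1, 0 °C → rt, 48–72 h; recrystallise (EtOAc–hexane)
Reagents that add atoms: none
Why: Proposed new method: an enantioselective intramolecular oxa-Michael (6-endo-trig) closure modelled on chalcone isomerase, in which the quinuclidine nitrogen activates the 2'-OH while the thiourea N–H pair binds the carbonyl and α-methoxy oxygens in a two-point contact, so the phenol oxygen adds to one face of C-β and sets C2 (R), and enol 8 is then protonated at C3 under amine-mediated equilibration to the trans (3R) isomer with aryl and OMe both equatorial; the closest known reaction types are the cinchona-thiourea-catalysed oxa-Michael cyclisation of activated 2'-hydroxychalcones (alkylidene β-ketoesters) to flavanones and the racemic base-mediated closure of 2'-hydroxy-α-methoxychalcones to trans-3-methoxyflavanones.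

Step 5
Reactants: 9 (2R,3R)-6-(benzyloxy)-2-(3-hydroxy-4,5-dimethoxyphenyl)-3,5,7-trimethoxy-2,3-dihydro-4H-chromen-4-one
Product: 11 (2R,3R)-5,6-dihydroxy-2-(3-hydroxy-4,5-dimethoxyphenyl)-3,7-dimethoxy-2,3-dihydro-4H-chromen-4-one (target CNP0075601.1), via tris(dichloroboryl) ether 10 (not isolated)
Conditions: BCl3 (1 M in CH2Cl2, 6 equiv), pentamethylbenzene (3 equiv), CH2Cl2, −78 → 0 °C, Ar; then H2O, 0 °C
Reagents that add atoms: none
Why: Lewis-acid ether cleavage in which BCl3 removes the benzyl group at low temperature (cation trapped by pentamethylbenzene) and, on warming, the 5-OMe that sits in a six-membered boron chelate with the C4 carbonyl (SN2 attack of chloride on the methyl), while the non-chelated 7-, 4'-, 5'- and aliphatic 3-OMe groups survive and the stereocenters are untouched at or below 0 °C.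

**Compound list**

1 | 2,6-dimethoxybenzene-1,4-diol | COc1cc(O)cc(OC)c1O | starting material
2 | methoxyacetic acid | COCC(=O)O | starting material
3 | 1-(3,6-dihydroxy-2,4-dimethoxyphenyl)-2-methoxyethan-1-one | COCC(=O)c1c(O)cc(OC)c(O)c1OC | intermediate
4 | 1-[3-(benzyloxy)-6-hydroxy-2,4-dimethoxyphenyl]-2-methoxyethan-1-one | COCC(=O)c1c(O)cc(OC)c(OCc2ccccc2)c1OC | intermediate
5 | 3-hydroxy-4,5-dimethoxybenzaldehyde | COc1cc(C=O)cc(O)c1OC | starting material
6 | 1-[3-(benzyloxy)-6-hydroxy-2,4-dimethoxyphenyl]-3-hydroxy-3-(3-hydroxy-4,5-dimethoxyphenyl)-2-methoxypropan-1-one (aldol adduct, diastereomer mixture, not isolated) | COC(C(O)c1cc(O)c(OC)c(OC)c1)C(=O)c1c(O)cc(OC)c(OCc2ccccc2)c1OC | intermediate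
7 | (Z)-1-[3-(benzyloxy)-6-hydroxy-2,4-dimethoxyphenyl]-3-(3-hydroxy-4,5-dimethoxyphenyl)-2-methoxyprop-2-en-1-one | CO/C(=C\c1cc(O)c(OC)c(OC)c1)C(=O)c1c(O)cc(OC)c(OCc2ccccc2)c1OC | intermediate
8 | (2R)-6-(benzyloxy)-2-(3-hydroxy-4,5-dimethoxyphenyl)-3,5,7-trimethoxy-2H-chromen-4-ol (C3-enol, not isolated) | COc1cc2c(c(OC)c1OCc1ccccc1)C(O)=C(OC)[C@@H](c1cc(O)c(OC)c(OC)c1)O2 | intermediate
9 | (2R,3R)-6-(benzyloxy)-2-(3-hydroxy-4,5-dimethoxyphenyl)-3,5,7-trimethoxy-2,3-dihydro-4H-chromen-4-one | COc1cc2c(c(OC)c1OCc1ccccc1)C(=O)[C@H](OC)[C@@H](c1cc(O)c(OC)c(OC)c1)O2 | intermediate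
10 | (2R,3R)-5,6-bis(dichloroboryloxy)-2-[3-(dichloroboryloxy)-4,5-dimethoxyphenyl]-3,7-dimethoxy-2,3-dihydro-4H-chromen-4-one (not isolated) | COc1cc2c(c(OB(Cl)Cl)c1OB(Cl)Cl)C(=O)[C@H](OC)[C@@H](c1cc(OB(Cl)Cl)c(OC)c(OC)c1)O2 | intermediate
11 | (2R,3R)-5,6-dihydroxy-2-(3-hydroxy-4,5-dimethoxyphenyl)-3,7-dimethoxy-2,3-dihydro-4H-chromen-4-one | COc1cc2c(c(O)c1O)C(=O)[C@H](OC)[C@@H](c1cc(O)c(OC)c(OC)c1)O2 | target

**Step count and risks**

Total steps: 5. Longest linear sequence: 5 (1 → 3 → 4 → 7 → 9 → 11).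

Most likely to fail, in order:

1. Step 4 (catalytic closure). The α-methoxy group and the electron-rich B ring make C-β a weak acceptor, so conversion or ee may be low, and the sense of induction has to be established. Fallback, setting out from 7 and coming back at 9: close 7 under thermodynamic control (NaOAc, EtOH, reflux) to the racemic trans-flavanone, which is 9 together with its mirror image (2S,3S)-6-(benzyloxy)-2-(3-hydroxy-4,5-dimethoxyphenyl)-3,5,7-trimethoxy-2,3-dihydro-4H-chromen-4-one F1. Resolve the racemate by preparative chiral SFC on an amylose tris(3,5-dimethylphenylcarbamate) phase to give 9. F1 is returned to 7 by KOH-mediated ring opening (retro-oxa-Michael) and recycled.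

2. Step 5 (BCl3 unmasking). The flanked 4'-OMe or the 3-OMe could also be cleaved, and a Lewis acid on the finished flavanone could open ring C and erode C2. Fallback, setting out from 3 and coming back at 11, moves the Lewis acid to the achiral ketone stage and ends with a neutral hydrogenolysis:
   - BCl3 (CH2Cl2, 0 °C) on 3 cleaves only the carbonyl-chelated 2-OMe and gives 1-(2,3,6-trihydroxy-4-methoxyphenyl)-2-methoxyethan-1-one F2.
   - Ph2CCl2 (Ph2O, 170 °C) ties the catechol as the ketal 1-(5-hydroxy-7-methoxy-2,2-diphenyl-1,3-benzodioxol-4-yl)-2-methoxyethan-1-one F3, leaving only the chelated OH free.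
   - Claisen–Schmidt condensation with 5 (KOH, EtOH) gives (Z)-1-(5-hydroxy-7-methoxy-2,2-diphenyl-1,3-benzodioxol-4-yl)-3-(3-hydroxy-4,5-dimethoxyphenyl)-2-methoxyprop-2-en-1-one F4.
   - The same thiourea-catalysed oxa-Michael closure gives (2R,3R)-5,6-(diphenylmethylenedioxy)-2-(3-hydroxy-4,5-dimethoxyphenyl)-3,7-dimethoxy-2,3-dihydro-4H-chromen-4-one F5.
   - H2 over Pd/C (THF–MeOH, rt) removes the ketal and gives 11.

3. Step 3 (Claisen–Schmidt). The aldehyde reacts as its phenoxide and the hindered α-methoxy ketone is a sluggish donor, so conversion may stall. Fallback, setting out from 5 and coming back at 11, changes the protecting-group plan so that the electrophile is a neutral aldehyde and no free B-ring phenol enters the catalytic step: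
   - BnBr, K2CO3, DMF converts 5 into 3-(benzyloxy)-4,5-dimethoxybenzaldehyde F6.
   - Condensation of F6 with 4 (KOH, EtOH) gives (Z)-1-[3-(benzyloxy)-6-hydroxy-2,4-dimethoxyphenyl]-3-[3-(benzyloxy)-4,5-dimethoxyphenyl]-2-methoxyprop-2-en-1-one F7.
   - The thiourea-catalysed closure gives (2R,3R)-6-(benzyloxy)-2-[3-(benzyloxy)-4,5-dimethoxyphenyl]-3,5,7-trimethoxy-2,3-dihydro-4H-chromen-4-one F8.
   - BCl3 with pentamethylbenzene, as in step 5, cleaves both benzyl ethers and the 5-OMe and gives 11.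

**Further compounds**

F1 | step 4 | (2S,3S)-6-(benzyloxy)-2-(3-hydroxy-4,5-dimethoxyphenyl)-3,5,7-trimethoxy-2,3-dihydro-4H-chromen-4-one | COc1cc2c(c(OC)c1OCc1ccccc1)C(=O)[C@@H](OC)[C@H](c1cc(O)c(OC)c(OC)c1)O2
F2 | step 5 | 1-(2,3,6-trihydroxy-4-methoxyphenyl)-2-methoxyethan-1-one | COCC(=O)c1c(O)cc(OC)c(O)c1O
F3 | step 5 | 1-(5-hydroxy-7-methoxy-2,2-diphenyl-1,3-benzodioxol-4-yl)-2-methoxyethan-1-one | COCC(=O)c1c(O)cc(OC)c2OC(c3ccccc3)(c3ccccc3)Oc12
F4 | step 5 | (Z)-1-(5-hydroxy-7-methoxy-2,2-diphenyl-1,3-benzodioxol-4-yl)-3-(3-hydroxy-4,5-dimethoxyphenyl)-2-methoxyprop-2-en-1-one | CO/C(=C\c1cc(O)c(OC)c(OC)c1)C(=O)c1c(O)cc(OC)c2OC(c3ccccc3)(c3ccccc3)Oc12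
F5 | step 5 | (2R,3R)-5,6-(diphenylmethylenedioxy)-2-(3-hydroxy-4,5-dimethoxyphenyl)-3,7-dimethoxy-2,3-dihydro-4H-chromen-4-one | COc1cc2c(c3OC(c4ccccc4)(c4ccccc4)Oc13)C(=O)[C@H](OC)[C@@H](c1cc(O)c(OC)c(OC)c1)O2
F6 | step 3 | 3-(benzyloxy)-4,5-dimethoxybenzaldehyde | COc1cc(C=O)cc(OCc2ccccc2)c1OC
F7 | step 3 | (Z)-1-[3-(benzyloxy)-6-hydroxy-2,4-dimethoxyphenyl]-3-[3-(benzyloxy)-4,5-dimethoxyphenyl]-2-methoxyprop-2-en-1-one | CO/C(=C\c1cc(OCc2ccccc2)c(OC)c(OC)c1)C(=O)c1c(O)cc(OC)c(OCc2ccccc2)c1OC
F8 | step 3 | (2R,3R)-6-(benzyloxy)-2-[3-(benzyloxy)-4,5-dimethoxyphenyl]-3,5,7-trimethoxy-2,3-dihydro-4H-chromen-4-one | COc1cc2c(c(OC)c1OCc1ccccc1)C(=O)[C@H](OC)[C@@H](c1cc(OCc3ccccc3)c(OC)c(OC)c1)O2
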